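**Plan**
- Retrosynthesis: the five benzyl ethers come off last. Flavone 1 is cut at C2 (C1'–C2, C2–C3, C2–O1, with C2 supplied by CO) into an aryl bromide and a 2-hydroxyacetophenone.
- Flavone 2 is cut at O1–C2, C3–C4 and C4–C4a into an arylacetylene and a formyl group ortho to the one free hydroxyl of a 4-aryl-3,5-bis(silyloxy)phenol.
- Ring A of flavone 2 is cut at C6–C7, C8–C8a and C4a–C8a into a 2-aryl-3-siloxycyclobutenone and (triisopropylsilyloxy)acetylene. This works because C6 carries the aryl group between the oxygens on C5 and C7, while the oxygen on C8a, para to C6, is the pyranone oxygen and must be the only free one.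
- The cyclobutenone comes from an arylketene/ethoxyacetylene (2+2) adduct. That cycloaddition puts the aryl group on C4, not C2, so the enol ether is transposed by hydrolysis to the dione enol and O-silylation.
- Forward order of rings: cyclobutenone, ring A of flavone 2, pyranone of flavone 2, pyranone of flavone 1. Ring A of flavone 1 and both rings B are bought.
- Stereochemistry: the target has no stereocentre; the racemic centres of three intermediates are erased on the way.

Key step: step 6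

Remark: the target SMILES has no stereodescriptor. Its biaryl axis has only hydroxyl groups and hydrogen in the ortho positions and is taken as freely rotating, so no axial configuration is controlled.

**Route**

Step 1
Reactants: 1 2-(5-bromo-2-hydroxyphenyl)acetic acid
Product: 2 2-(2-benzyloxy-5-bromophenyl)acetic acid
Conditions: BnBr (1.3 equiv), NaOH (aq), EtOH, reflux; then HCl
Reagents that add atoms: benzyl bromide, BrCc1ccccc1
Why: Williamson etherification of the dianion, in which the phenoxide is alkylated faster than the carboxylate and any benzyl ester is saponified by the excess hydroxide.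

Step 2
Reactants: 2 2-(2-benzyloxy-5-bromophenyl)acetic acid; 3 ethoxyacetylene
Product: 6 4-(2-benzyloxy-5-bromophenyl)-3-ethoxycyclobut-2-en-1-one (racemic), via acid chloride 4 (not isolated), via arylketene 5 (not isolated)
Conditions: (COCl)2, cat. DMF, CH2Cl2, 0 °C to rt; concentrate; 3 (3 equiv), Et3N (slow addition), Et2O, 0 °C to rt
Reagents that add atoms: none
Why: Dehydrochlorination of the acid chloride gives the arylketene, which enters the ketene–ynol ether (2+2) cycloaddition with the CH carbon of the alkyne bonding to the ketene carbonyl carbon, so the aryl group should end on C4 as a racemic centre.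

Step 3
Reactants: 6 4-(2-benzyloxy-5-bromophenyl)-3-ethoxycyclobut-2-en-1-one
Product: 7 2-(2-benzyloxy-5-bromophenyl)-3-hydroxycyclobut-2-en-1-one
Conditions: 1 M HCl, THF, rt
Reagents that add atoms: water, O
Why: Acid hydrolysis of the vinylogous ester gives the 2-arylcyclobutane-1,3-dione, which enolises toward the aryl-bearing carbon (erasing the C4 centre) to the conjugated vinylogous acid, separable by bicarbonate extraction.

Step 4
Reactants: 7 2-(2-benzyloxy-5-bromophenyl)-3-hydroxycyclobut-2-en-1-one; 8 triisopropylsilyl trifluoromethanesulfonate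
Product: 9 2-(2-benzyloxy-5-bromophenyl)-3-(triisopropylsilyloxy)cyclobut-2-en-1-one
Conditions: 8 (1.1 equiv), Et3N, CH2Cl2, −78 to 0 °C
Reagents that add atoms: none
Why: O-silylation of the delocalised anion of the vinylogous acid, whose two oxygens are equivalent, can give only the 2-aryl-3-siloxy isomer, which completes the transposition of the enol ether.

Step 5
Reactants: 10 ethyl dibromoacetate; 8 triisopropylsilyl trifluoromethanesulfonate
Product: 12 (triisopropylsilyloxy)acetylene, via lithium ethynolate 11 (not isolated)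
Conditions: t-BuLi (4 equiv), THF, −78 to 0 °C; 8, −78 °C to rt
Reagents that add atoms: none
Why: Double bromine–lithium exchange on the α,α-dibromo ester with loss of lithium ethoxide is the established route to lithium ynolates, and the bulky silyl triflate should capture the ynolate on oxygen as in the Kowalski silyl ynol ether synthesis.

Step 6
Reactants: 9 2-(2-benzyloxy-5-bromophenyl)-3-(triisopropylsilyloxy)cyclobut-2-en-1-one; 12 (triisopropylsilyloxy)acetylene
Product: 17 4-(2-benzyloxy-5-bromophenyl)-3,5-bis(triisopropylsilyloxy)phenol, via vinylketene 13 (not isolated), via vinylcyclobutenone 14 (not isolated), via dienylketene 15 (not isolated), via cyclohexadienone 16 (not isolated)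
Conditions: 12 (2 equiv), toluene, 110 to 140 °C, sealed tube
Reagents that add atoms: none
Why: Heating should open 9 by 4π-electrocyclic cleavage of C1–C4 to the aryl(siloxyvinyl)ketene 13, whose ketene carbon is attacked by the nucleophilic CH carbon of 12 in a (2+2) cycloaddition that gives the 4-vinylcyclobutenone 14 with a transient racemic quaternary centre. A second 4π opening gives dienylketene 15, and the six-membered ring closes by thermal 6π-electrocyclisation between the ketene carbon and the CH2 terminus of the siloxyvinyl group to dienone 16, which tautomerises to phenol 17. This is a Danheiser benzannulation of a cyclobutenone with a siloxyalkyne, closest to the known resorcinol syntheses from cyclobutenones or vinylketenes and triisopropylsilyl ynol ethers. No stereocentre survives, so only regio- and chemoselectivity matter. Regioselectivity follows from the polarity of the ynol ether, whose oxygen-bearing carbon bonds to the aryl-bearing α-carbon of the ketene, so the aryl group ends between the two siloxy groups and the free hydroxyl para to it. Closure on the siloxyvinyl terminus should win over closure on the arene because that terminus is a nucleophilic enol ether carbon and no dearomatisation is needed, and the geometric isomers of 15 can equilibrate through 14.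

Step 7
Reactants: 17 4-(2-benzyloxy-5-bromophenyl)-3,5-bis(triisopropylsilyloxy)phenol
Product: 18 3-(2-benzyloxy-5-bromophenyl)-6-hydroxy-2,4-bis(triisopropylsilyloxy)benzaldehyde
Conditions: MgCl2, Et3N, (CH2O)n, THF, reflux
Reagents that add atoms: paraformaldehyde (formaldehyde units), C=O
Why: Magnesium-mediated ortho-formylation of a phenol (Casnati–Skattebøl) is directed by the phenoxide; the two ortho positions of 17 are equivalent and the para position is blocked, so one aldehyde should form and the silyl ethers stay untouched.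

Step 8
Reactants: 18 3-(2-benzyloxy-5-bromophenyl)-6-hydroxy-2,4-bis(triisopropylsilyloxy)benzaldehyde; 19 1-(benzyloxy)-4-ethynylbenzene
Product: 21 1-[3-(2-benzyloxy-5-bromophenyl)-6-hydroxy-2,4-bis(triisopropylsilyloxy)phenyl]-3-(4-benzyloxyphenyl)prop-2-yn-1-one, via carbinol 20 (not isolated)
Conditions: 19 (2.5 equiv), n-BuLi (2.3 equiv), THF, −78 °C; 18, −78 °C; NH4Cl (aq) at −78 °C; crude, MnO2, CH2Cl2, rt
Reagents that add atoms: none
Why: 1,2-Addition of a lithium acetylide to the aldehyde (one extra equivalent for the phenol, cold quench to prevent silyl migration) followed by MnO2 oxidation of the benzylic, propargylic carbinol, whose racemic centre is erased, is a standard entry to o-hydroxyaryl ynones.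

Step 9
Reactants: 21 1-[3-(2-benzyloxy-5-bromophenyl)-6-hydroxy-2,4-bis(triisopropylsilyloxy)phenyl]-3-(4-benzyloxyphenyl)prop-2-yn-1-one
Product: 23 6-(2-benzyloxy-5-bromophenyl)-2-(4-benzyloxyphenyl)-5,7-bis(triisopropylsilyloxy)-4H-chromen-4-one, via enaminone 22 (not isolated)
Conditions: Et2NH, THF/EtOH, rt to 50 °C
Reagents that add atoms: none
Why: Amine-mediated 6-endo cyclisation of an o-hydroxyaryl ynone: conjugate addition of Et2NH gives the β-enaminone, whose β-carbon is the only electrophilic site, so the single free phenol closes the pyranone by addition–elimination and no aurone can form.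

Step 10
Reactants: 23 6-(2-benzyloxy-5-bromophenyl)-2-(4-benzyloxyphenyl)-5,7-bis(triisopropylsilyloxy)-4H-chromen-4-one
Product: 25 5,7-bis(benzyloxy)-6-(2-benzyloxy-5-bromophenyl)-2-(4-benzyloxyphenyl)-4H-chromen-4-one, via dicesium bisphenoxide 24 (not isolated)
Conditions: CsF, BnBr (excess), DMF, rt to 70 °C
Reagents that add atoms: benzyl bromide, BrCc1ccccc1
Why: Fluoride cleaves the aryl silyl ethers to cesium phenoxides that are benzylated in the same flask (one-pot desilylation and Williamson etherification); heating serves the chelated, flanked 5-oxygen.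

Step 11
Reactants: 26 1-(2,6-dihydroxy-4-methoxyphenyl)ethanone
Product: 27 1-(2-benzyloxy-6-hydroxy-4-methoxyphenyl)ethanone
Conditions: BnBr (1.0 equiv), K2CO3, acetone, reflux
Reagents that add atoms: benzyl bromide, BrCc1ccccc1
Why: Williamson mono-alkylation of the symmetric diol should stop after one benzyl group because the remaining hydroxyl is then locked in a hydrogen bond to the carbonyl.

Step 12
Reactants: 25 5,7-bis(benzyloxy)-6-(2-benzyloxy-5-bromophenyl)-2-(4-benzyloxyphenyl)-4H-chromen-4-one; 27 1-(2-benzyloxy-6-hydroxy-4-methoxyphenyl)ethanone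
Product: 30 5-benzyloxy-2-{4-benzyloxy-3-[5,7-bis(benzyloxy)-2-(4-benzyloxyphenyl)-4-oxo-4H-chromen-6-yl]phenyl}-7-methoxy-4H-chromen-4-one, via aryl ester 28 (not isolated), via 1,3-diketone 29 (not isolated)
Conditions: Pd(OAc)2 (5 mol %), 1,4-bis(diphenylphosphino)butane, DBU (3 equiv), 27 (2 equiv), CO (10 bar), DMSO, 120 °C; then AcOH, 90 °C
Reagents that add atoms: carbon monoxide, [C-]#[O+]
Why: Palladium-catalysed carbonylative coupling of an aryl bromide with a 2-hydroxyacetophenone: oxidative addition to zerovalent palladium and CO insertion give an acylpalladium that the phenoxide captures as the aryl ester, and DBU then drives the Baker–Venkataraman acyl shift and cyclodehydration, which the acetic acid finish completes.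

Step 13
Reactants: 30 5-benzyloxy-2-{4-benzyloxy-3-[5,7-bis(benzyloxy)-2-(4-benzyloxyphenyl)-4-oxo-4H-chromen-6-yl]phenyl}-7-methoxy-4H-chromen-4-one
Product: 31 5-hydroxy-2-{4-hydroxy-3-[5,7-dihydroxy-2-(4-hydroxyphenyl)-4-oxo-4H-chromen-6-yl]phenyl}-7-methoxy-4H-chromen-4-one (CNP0277373.0)
Conditions: H2 (1 atm), palladium on carbon (Pd/C), THF/MeOH, rt
Reagents that add atoms: none
Why: Catalytic hydrogenolysis should remove all five benzyl ethers and leave the methyl ether; the reaction is stopped at the calculated uptake so the pyranone double bonds are not reduced.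

**Compound list**

1 | 2-(5-bromo-2-hydroxyphenyl)acetic acid | OC(=O)Cc1cc(Br)ccc1O | starting material
2 | 2-(2-benzyloxy-5-bromophenyl)acetic acid | OC(=O)Cc1cc(Br)ccc1OCc1ccccc1 | intermediate
3 | ethoxyacetylene | CCOC#C | starting material
4 | 2-(2-benzyloxy-5-bromophenyl)acetyl chloride | ClC(=O)Cc1cc(Br)ccc1OCc1ccccc1 | intermediate
5 | (2-benzyloxy-5-bromophenyl)ketene | O=C=Cc1cc(Br)ccc1OCc1ccccc1 | intermediate
6 | 4-(2-benzyloxy-5-bromophenyl)-3-ethoxycyclobut-2-en-1-one (racemic) | O=C1C=C(OCC)C1c1cc(Br)ccc1OCc1ccccc1 | intermediate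
7 | 2-(2-benzyloxy-5-bromophenyl)-3-hydroxycyclobut-2-en-1-one | O=C1CC(O)=C1c1cc(Br)ccc1OCc1ccccc1 | intermediate
8 | triisopropylsilyl trifluoromethanesulfonate | CC(C)[Si](C(C)C)(C(C)C)OS(=O)(=O)C(F)(F)F | starting material
9 | 2-(2-benzyloxy-5-bromophenyl)-3-(triisopropylsilyloxy)cyclobut-2-en-1-one | O=C1CC(O[Si](C(C)C)(C(C)C)C(C)C)=C1c1cc(Br)ccc1OCc1ccccc1 | intermediate
10 | ethyl dibromoacetate | CCOC(=O)C(Br)Br | starting material
11 | lithium ethynolate | [Li+].[O-]C#C | intermediate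
12 | (triisopropylsilyloxy)acetylene | C#CO[Si](C(C)C)(C(C)C)C(C)C | intermediate
13 | (2-benzyloxy-5-bromophenyl)[1-(triisopropylsilyloxy)ethenyl]ketene | O=C=C(c1cc(Br)ccc1OCc1ccccc1)C(=C)O[Si](C(C)C)(C(C)C)C(C)C | intermediate
14 | 4-(2-benzyloxy-5-bromophenyl)-3-(triisopropylsilyloxy)-4-[1-(triisopropylsilyloxy)ethenyl]cyclobut-2-en-1-one (racemic) | O=C1C=C(O[Si](C(C)C)(C(C)C)C(C)C)C1(c1cc(Br)ccc1OCc1ccccc1)C(=C)O[Si](C(C)C)(C(C)C)C(C)C | intermediate
15 | 4-(2-benzyloxy-5-bromophenyl)-3,5-bis(triisopropylsilyloxy)hexa-1,3,5-trien-1-one, ketene carbon and siloxyvinyl group cis on the central double bond | O=C=C/C(O[Si](C(C)C)(C(C)C)C(C)C)=C(/c1cc(Br)ccc1OCc1ccccc1)C(=C)O[Si](C(C)C)(C(C)C)C(C)C | intermediate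
16 | 4-(2-benzyloxy-5-bromophenyl)-3,5-bis(triisopropylsilyloxy)cyclohexa-2,4-dien-1-one | O=C1C=C(O[Si](C(C)C)(C(C)C)C(C)C)C(c2cc(Br)ccc2OCc2ccccc2)=C(O[Si](C(C)C)(C(C)C)C(C)C)C1 | intermediate
17 | 4-(2-benzyloxy-5-bromophenyl)-3,5-bis(triisopropylsilyloxy)phenol | Oc1cc(O[Si](C(C)C)(C(C)C)C(C)C)c(-c2cc(Br)ccc2OCc2ccccc2)c(O[Si](C(C)C)(C(C)C)C(C)C)c1 | intermediate
18 | 3-(2-benzyloxy-5-bromophenyl)-6-hydroxy-2,4-bis(triisopropylsilyloxy)benzaldehyde | O=Cc1c(O)cc(O[Si](C(C)C)(C(C)C)C(C)C)c(-c2cc(Br)ccc2OCc2ccccc2)c1O[Si](C(C)C)(C(C)C)C(C)C | intermediate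
19 | 1-(benzyloxy)-4-ethynylbenzene | C#Cc1ccc(OCc2ccccc2)cc1 | starting material
20 | 1-[3-(2-benzyloxy-5-bromophenyl)-6-hydroxy-2,4-bis(triisopropylsilyloxy)phenyl]-3-(4-benzyloxyphenyl)prop-2-yn-1-ol (racemic) | OC(C#Cc1ccc(OCc2ccccc2)cc1)c1c(O)cc(O[Si](C(C)C)(C(C)C)C(C)C)c(-c2cc(Br)ccc2OCc2ccccc2)c1O[Si](C(C)C)(C(C)C)C(C)C | intermediate
21 | 1-[3-(2-benzyloxy-5-bromophenyl)-6-hydroxy-2,4-bis(triisopropylsilyloxy)phenyl]-3-(4-benzyloxyphenyl)prop-2-yn-1-one | O=C(C#Cc1ccc(OCc2ccccc2)cc1)c1c(O)cc(O[Si](C(C)C)(C(C)C)C(C)C)c(-c2cc(Br)ccc2OCc2ccccc2)c1O[Si](C(C)C)(C(C)C)C(C)C | intermediate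
22 | 1-[3-(2-benzyloxy-5-bromophenyl)-6-hydroxy-2,4-bis(triisopropylsilyloxy)phenyl]-3-(4-benzyloxyphenyl)-3-(diethylamino)prop-2-en-1-one (double-bond geometry not fixed) | CCN(CC)C(=CC(=O)c1c(O)cc(O[Si](C(C)C)(C(C)C)C(C)C)c(-c2cc(Br)ccc2OCc2ccccc2)c1O[Si](C(C)C)(C(C)C)C(C)C)c1ccc(OCc2ccccc2)cc1 | intermediate
23 | 6-(2-benzyloxy-5-bromophenyl)-2-(4-benzyloxyphenyl)-5,7-bis(triisopropylsilyloxy)-4H-chromen-4-one | O=c1cc(-c2ccc(OCc3ccccc3)cc2)oc2cc(O[Si](C(C)C)(C(C)C)C(C)C)c(-c3cc(Br)ccc3OCc3ccccc3)c(O[Si](C(C)C)(C(C)C)C(C)C)c12 | intermediate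
24 | dicesium 6-(2-benzyloxy-5-bromophenyl)-2-(4-benzyloxyphenyl)-4-oxo-4H-chromene-5,7-bis(olate) | [Cs+].[Cs+].O=c1cc(-c2ccc(OCc3ccccc3)cc2)oc2cc([O-])c(-c3cc(Br)ccc3OCc3ccccc3)c([O-])c12 | intermediate
25 | 5,7-bis(benzyloxy)-6-(2-benzyloxy-5-bromophenyl)-2-(4-benzyloxyphenyl)-4H-chromen-4-one | O=c1cc(-c2ccc(OCc3ccccc3)cc2)oc2cc(OCc3ccccc3)c(-c3cc(Br)ccc3OCc3ccccc3)c(OCc3ccccc3)c12 | intermediate
26 | 1-(2,6-dihydroxy-4-methoxyphenyl)ethanone | CC(=O)c1c(O)cc(OC)cc1O | starting material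
27 | 1-(2-benzyloxy-6-hydroxy-4-methoxyphenyl)ethanone | CC(=O)c1c(O)cc(OC)cc1OCc1ccccc1 | intermediate
28 | 2-acetyl-3-benzyloxy-5-methoxyphenyl 4-benzyloxy-3-[5,7-bis(benzyloxy)-2-(4-benzyloxyphenyl)-4-oxo-4H-chromen-6-yl]benzoate | CC(=O)c1c(OCc2ccccc2)cc(OC)cc1OC(=O)c1ccc(OCc2ccccc2)c(-c2c(OCc3ccccc3)cc3oc(-c4ccc(OCc5ccccc5)cc4)cc(=O)c3c2OCc2ccccc2)c1 | intermediate
29 | 1-(2-benzyloxy-6-hydroxy-4-methoxyphenyl)-3-{4-benzyloxy-3-[5,7-bis(benzyloxy)-2-(4-benzyloxyphenyl)-4-oxo-4H-chromen-6-yl]phenyl}propane-1,3-dione | O=C(CC(=O)c1ccc(OCc2ccccc2)c(-c2c(OCc3ccccc3)cc3oc(-c4ccc(OCc5ccccc5)cc4)cc(=O)c3c2OCc2ccccc2)c1)c1c(O)cc(OC)cc1OCc1ccccc1 | intermediate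
30 | 5-benzyloxy-2-{4-benzyloxy-3-[5,7-bis(benzyloxy)-2-(4-benzyloxyphenyl)-4-oxo-4H-chromen-6-yl]phenyl}-7-methoxy-4H-chromen-4-one | COc1cc(OCc2ccccc2)c2c(=O)cc(-c3ccc(OCc4ccccc4)c(-c4c(OCc5ccccc5)cc5oc(-c6ccc(OCc7ccccc7)cc6)cc(=O)c5c4OCc4ccccc4)c3)oc2c1 | intermediate
31 | 5-hydroxy-2-{4-hydroxy-3-[5,7-dihydroxy-2-(4-hydroxyphenyl)-4-oxo-4H-chromen-6-yl]phenyl}-7-methoxy-4H-chromen-4-one (CNP0277373.0) | COc1cc(O)c2c(=O)cc(-c3ccc(O)c(-c4c(O)cc5oc(-c6ccc(O)cc6)cc(=O)c5c4O)c3)oc2c1 | target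

**Count and risks**

Total step count: 13. Longest linear sequence: 11 steps (steps 1–4, 6–10, 12, 13); steps 5 and 11 are side branches.

Most likely to fail, step 6. The siloxy group on C3 stabilises cyclobutenone 9 as a vinylogous silyl ester, so ring opening may be slow at temperatures where 12 isomerises to the silylketene. The first new bond to the ring also has to form at the crowded aryl-bearing ketene α-carbon. The fallback forms the ring through the regioisomeric cyclobutenone and differentiates the oxygens in another way. It sets out from ketene 5, generated from 2 as in step 2, and comes back at 25.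
- Ketene 5 is trapped with 12 in place of 3, giving 4-(2-benzyloxy-5-bromophenyl)-3-(triisopropylsilyloxy)cyclobut-2-en-1-one F1, whose C4 aryl group assists ring opening.
- Heating F1 with more 12 bonds the ynol ether to an unsubstituted ring carbon and gives 2-(2-benzyloxy-5-bromophenyl)-3,5-bis(triisopropylsilyloxy)phenol F2.
- Magnesium-mediated formylation at the one free ortho position gives 3-(2-benzyloxy-5-bromophenyl)-2-hydroxy-4,6-bis(triisopropylsilyloxy)benzaldehyde F3.
- Mitsunobu benzylation (BnOH, PPh3, diisopropyl azodicarboxylate) gives 2-benzyloxy-3-(2-benzyloxy-5-bromophenyl)-4,6-bis(triisopropylsilyloxy)benzaldehyde F4.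
- The lithium acetylide of 19 adds to give 1-[2-benzyloxy-3-(2-benzyloxy-5-bromophenyl)-4,6-bis(triisopropylsilyloxy)phenyl]-3-(4-benzyloxyphenyl)prop-2-yn-1-ol F5, and MnO2 oxidises it to 1-[2-benzyloxy-3-(2-benzyloxy-5-bromophenyl)-4,6-bis(triisopropylsilyloxy)phenyl]-3-(4-benzyloxyphenyl)prop-2-yn-1-one F6.
- Tetrabutylammonium fluoride removes both silyl groups. Only the phenoxide ortho to the ynone can reach the triple bond, and 6-endo closure gives 5-benzyloxy-6-(2-benzyloxy-5-bromophenyl)-2-(4-benzyloxyphenyl)-7-hydroxy-4H-chromen-4-one F7.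
- Benzylation of F7 (BnBr, K2CO3, DMF) gives 25.

Second, step 5. The acidic α-hydrogen of 10 may be removed in competition with bromine–lithium exchange, and the resulting mixture of lithiated species may be silylated on carbon or lost on work-up. The fallback uses a substituted ynol ether made by the Kowalski ester homologation, which also brings in the formyl carbon. It sets out from 8 and 9 and comes back at 18, so step 7 is skipped.
- Methyl dimethoxyacetate is treated with CH2Br2 and lithium 2,2,6,6-tetramethylpiperidide, then LiN(SiMe3)2 and n-BuLi, to give lithium 3,3-dimethoxyprop-1-yn-1-olate F8.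
- O-Silylation of F8 with 8 gives 3,3-dimethoxy-1-(triisopropylsilyloxy)prop-1-yne F9.
- Benzannulation of 9 with F9 under the conditions of step 6 puts the substituted alkyne carbon ortho to the new hydroxyl and gives 4-(2-benzyloxy-5-bromophenyl)-2-(dimethoxymethyl)-3,5-bis(triisopropylsilyloxy)phenol F10.
- Mild acetal hydrolysis (pyridinium p-toluenesulfonate, acetone/water) gives 18.

Third, step 12. The hindered, hydrogen-bonded phenol 27 may capture the acylpalladium too slowly, so that reduction of the bromide or breakdown of the flavone under DBU at 120 °C takes over. The fallback separates carbonylation from the acyl transfer and uses only classical steps. It sets out from 25 and comes back at 30.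
- Methoxycarbonylation (Pd(OAc)2, Xantphos, CO 1 atm, MeOH, Et3N, 70 °C) gives methyl 4-benzyloxy-3-[5,7-bis(benzyloxy)-2-(4-benzyloxyphenyl)-4-oxo-4H-chromen-6-yl]benzoate F11.
- Saponification (LiOH, THF/water) gives 4-benzyloxy-3-[5,7-bis(benzyloxy)-2-(4-benzyloxyphenyl)-4-oxo-4H-chromen-6-yl]benzoic acid F12.
- Carbodiimide esterification of F12 with 27 (EDC hydrochloride, DMAP, CH2Cl2) gives the isolated ester 28.
- Baker–Venkataraman rearrangement (KOtBu, THF) gives 29, and cyclodehydration (p-toluenesulfonic acid, toluene, 80 °C) gives 30.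

Further compounds
F1 | step 6 | 4-(2-benzyloxy-5-bromophenyl)-3-(triisopropylsilyloxy)cyclobut-2-en-1-one (racemic) | O=C1C=C(O[Si](C(C)C)(C(C)C)C(C)C)C1c1cc(Br)ccc1OCc1ccccc1
F2 | step 6 | 2-(2-benzyloxy-5-bromophenyl)-3,5-bis(triisopropylsilyloxy)phenol | Oc1cc(O[Si](C(C)C)(C(C)C)C(C)C)cc(O[Si](C(C)C)(C(C)C)C(C)C)c1-c1cc(Br)ccc1OCc1ccccc1
F3 | step 6 | 3-(2-benzyloxy-5-bromophenyl)-2-hydroxy-4,6-bis(triisopropylsilyloxy)benzaldehyde | O=Cc1c(O)c(-c2cc(Br)ccc2OCc2ccccc2)c(O[Si](C(C)C)(C(C)C)C(C)C)cc1O[Si](C(C)C)(C(C)C)C(C)C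
F4 | step 6 | 2-benzyloxy-3-(2-benzyloxy-5-bromophenyl)-4,6-bis(triisopropylsilyloxy)benzaldehyde | O=Cc1c(OCc2ccccc2)c(-c2cc(Br)ccc2OCc2ccccc2)c(O[Si](C(C)C)(C(C)C)C(C)C)cc1O[Si](C(C)C)(C(C)C)C(C)C
F5 | step 6 | 1-[2-benzyloxy-3-(2-benzyloxy-5-bromophenyl)-4,6-bis(triisopropylsilyloxy)phenyl]-3-(4-benzyloxyphenyl)prop-2-yn-1-ol (racemic) | OC(C#Cc1ccc(OCc2ccccc2)cc1)c1c(OCc2ccccc2)c(-c2cc(Br)ccc2OCc2ccccc2)c(O[Si](C(C)C)(C(C)C)C(C)C)cc1O[Si](C(C)C)(C(C)C)C(C)C
F6 | step 6 | 1-[2-benzyloxy-3-(2-benzyloxy-5-bromophenyl)-4,6-bis(triisopropylsilyloxy)phenyl]-3-(4-benzyloxyphenyl)prop-2-yn-1-one | O=C(C#Cc1ccc(OCc2ccccc2)cc1)c1c(OCc2ccccc2)c(-c2cc(Br)ccc2OCc2ccccc2)c(O[Si](C(C)C)(C(C)C)C(C)C)cc1O[Si](C(C)C)(C(C)C)C(C)C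
F7 | step 6 | 5-benzyloxy-6-(2-benzyloxy-5-bromophenyl)-2-(4-benzyloxyphenyl)-7-hydroxy-4H-chromen-4-one | O=c1cc(-c2ccc(OCc3ccccc3)cc2)oc2cc(O)c(-c3cc(Br)ccc3OCc3ccccc3)c(OCc3ccccc3)c12
F8 | step 5 | lithium 3,3-dimethoxyprop-1-yn-1-olate | [Li+].[O-]C#CC(OC)OC
F9 | step 5 | 3,3-dimethoxy-1-(triisopropylsilyloxy)prop-1-yne | COC(OC)C#CO[Si](C(C)C)(C(C)C)C(C)C
F10 | step 5 | 4-(2-benzyloxy-5-bromophenyl)-2-(dimethoxymethyl)-3,5-bis(triisopropylsilyloxy)phenol | COC(OC)c1c(O)cc(O[Si](C(C)C)(C(C)C)C(C)C)c(-c2cc(Br)ccc2OCc2ccccc2)c1O[Si](C(C)C)(C(C)C)C(C)C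
F11 | step 12 | methyl 4-benzyloxy-3-[5,7-bis(benzyloxy)-2-(4-benzyloxyphenyl)-4-oxo-4H-chromen-6-yl]benzoate | COC(=O)c1ccc(OCc2ccccc2)c(-c2c(OCc3ccccc3)cc3oc(-c4ccc(OCc5ccccc5)cc4)cc(=O)c3c2OCc2ccccc2)c1
F12 | step 12 | 4-benzyloxy-3-[5,7-bis(benzyloxy)-2-(4-benzyloxyphenyl)-4-oxo-4H-chromen-6-yl]benzoic acid | OC(=O)c1ccc(OCc2ccccc2)c(-c2c(OCc3ccccc3)cc3oc(-c4ccc(OCc5ccccc5)cc4)cc(=O)c3c2OCc2ccccc2)c1
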